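**Retrosynthetic overview**
1. Endgame: target 28 ⇐ debenzylation ⇐ acetate 27 ⇐ 2α-ol 26 ⇐ α-face hydroboration of C2=C3 in 24 ⇐ acid closure of C20–OH onto C7 (oxane bridge) in 23 ⇐ LiAlH4 ⇐ acid 22 ⇐ ring-closing metathesis (ring A) of acid 21.
2. Key disconnection C5–C10. The strategy rests on the adjacent stereocentres C10 (quaternary) and C5 of ring B lying between C20 and the benzylic C7–O bond of the oxane bridge: with C20 as a lactone carbonyl, C10=C20(OSi)–O–C7–C6=C5 is an allyl silyl ketene acetal, so an isochroman-3-one rearranges to ring B.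
3. Precursor 18 ⇐ C10 allylation of lactone 16 ⇐ oxidative lactonisation of diol 15 ⇐ CBS reduction (C7) of aryl dienyl ketone 14 ⇐ aryl bromide 12 + Weinreb amide 5.
4. 12 ⇐ 4-bromo-2-isopropylphenol 6 by ortho-formylation/Dakin (C11–O), benzylation, lithiation at C9 between Br and OBn, ethylene oxide (C10, C20); 5 ⇐ prenyl chloride/DMF, then HWE.
5. Ring order: aromatic ring C (bought) → isochromanone ring (temporary) → ring B (Claisen) → ring A (RCM) → oxane C20–O–C7.

Key step: step 11

Remarks on the chemistry:
- Atom labels C1–C20 are the abietane labels of the target carbons. The target is (2S,5S,7S,10R): 2α-OAc, 5α-H, 7β,20-epoxy.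
- 4-Bromo-2-isopropylphenol is taken as the commercial arene (it is also one NBS bromination from 2-isopropylphenol). Its bromine marks C8 before the second oxygen and the C9 chain are introduced, which avoids an unselective electrophilic acylation at C8 versus C14.
- The phenols are carried as benzyl ethers, so the last step is a neutral hydrogenolysis that spares the acetate and the benzylic ether bridge.
- The sense of induction in step 8 assumes the ortho-substituted aryl group acts as the large substituent. The configuration of 15 is to be confirmed (Mosher esters) and the antipodal catalyst used if the assignment is reversed.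

Step 1
Reactants: 1 prenyl chloride (1-chloro-3-methylbut-2-ene)
Product: 3 2,2-dimethylbut-3-enal, via prenylmagnesium chloride 2 (not isolated)
Conditions: Mg, THF, 0 °C (slow addition); DMF, −20 °C → rt; aq. HCl; distilled and used as a solution
Reagents that add atoms: N,N-dimethylformamide, CN(C)C=O
Why: Formylation of an allylic Grignard reagent: prenylmagnesium chloride should react with DMF through its γ (tertiary) carbon by the six-membered SE2' transition state, giving the α,α-dimethyl aldehyde after hydrolysis of the hemiaminal.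

Step 2
Reactants: 3 2,2-dimethylbut-3-enal; 4 diethyl [2-(methoxy(methyl)amino)-2-oxoethyl]phosphonate
Product: 5 (E)-N-methoxy-N,4,4-trimethylhexa-2,5-dienamide
Conditions: NaH, THF, 0 °C → rt
Reagents that add atoms: none
Why: Horner–Wadsworth–Emmons olefination of a non-enolisable aldehyde with a stabilised phosphonate should give the (E)-enamide.

Step 3
Reactants: 6 4-bromo-2-isopropylphenol
Product: 7 5-bromo-2-hydroxy-3-isopropylbenzaldehyde
Conditions: MgCl2, Et3N, (CH2O)n, MeCN, reflux; aq. HCl
Reagents that add atoms: paraformaldehyde (formaldehyde), C=O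
Why: Magnesium-mediated ortho-formylation (Casnati–Skattebøl): the magnesium phenoxide directs formaldehyde to the only free ortho position (C11), and a second equivalent of formaldehyde oxidises the benzylic alkoxide to the aldehyde.

Step 4
Reactants: 7 5-bromo-2-hydroxy-3-isopropylbenzaldehyde
Product: 8 5-bromo-3-isopropylbenzene-1,2-diol
Conditions: 30% H2O2, NaOH, THF–H2O, 0 °C → rt; then HCl (under N2)
Reagents that add atoms: hydrogen peroxide, OO
Why: Dakin oxidation: the hydroperoxide adduct of the ortho-hydroxybenzaldehyde rearranges with aryl migration to the aryl formate, which is hydrolysed in the same pot to the catechol.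

Step 5
Reactants: 8 5-bromo-3-isopropylbenzene-1,2-diol
Product: 9 1,2-bis(benzyloxy)-5-bromo-3-isopropylbenzene
Conditions: BnBr, K2CO3, DMF, 60 °C
Reagents that add atoms: benzyl bromide, BrCc1ccccc1
Why: Williamson ether synthesis on both phenols; benzyl ethers survive the bases, hydrides and metathesis that follow and come off by hydrogenolysis at the end.

Step 6
Reactants: 9 1,2-bis(benzyloxy)-5-bromo-3-isopropylbenzene; 10 ethylene oxide
Product: 12 2-[2,3-bis(benzyloxy)-6-bromo-4-isopropylphenyl]ethanol, via C9 aryllithium 11 (not isolated)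
Conditions: LDA, THF, −78 °C; then 10, BF3·OEt2, −78 °C; aq. work-up
Reagents that add atoms: none
Why: Directed ortho-metalation: the C9–H between bromine and the benzyloxy group is the most acidic ring proton and LDA removes it without halogen–metal exchange; the aryllithium opens BF3-activated ethylene oxide at −78 °C, below the temperature of benzyne formation.

Step 7
Reactants: 12 2-[2,3-bis(benzyloxy)-6-bromo-4-isopropylphenyl]ethanol; 5 (E)-N-methoxy-N,4,4-trimethylhexa-2,5-dienamide
Product: 14 (E)-1-[3,4-bis(benzyloxy)-2-(2-hydroxyethyl)-5-isopropylphenyl]-4,4-dimethylhexa-2,5-dien-1-one, via dilithiated alkoxide 13 (not isolated)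
Conditions: n-BuLi (2.1 equiv), THF, −78 °C; then 5, −78 → −20 °C; aq. NH4Cl
Reagents that add atoms: none
Why: Bromine–lithium exchange on the lithium alkoxide gives the C8 aryllithium, which adds once and in 1,2-fashion to the Weinreb amide (stable chelated tetrahedral intermediate), so the aryl dienyl ketone appears only on work-up.

Step 8
Reactants: 14 (E)-1-[3,4-bis(benzyloxy)-2-(2-hydroxyethyl)-5-isopropylphenyl]-4,4-dimethylhexa-2,5-dien-1-one
Product: 15 (1S,2E)-1-[3,4-bis(benzyloxy)-2-(2-hydroxyethyl)-5-isopropylphenyl]-4,4-dimethylhexa-2,5-dien-1-ol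
Conditions: (R)-2-methyl-CBS-oxazaborolidine, catecholborane (2.5 equiv), toluene, −78 °C; MeOH, aq. NaOH wash
Reagents that add atoms: none
Why: Corey–Bakshi–Shibata reduction with catecholborane (which leaves the alkenes alone at −78 °C): with the ortho-substituted aryl group as the large and the planar (E)-alkenyl group as the small substituent, the (R)-catalyst should deliver hydride to give the (S)-carbinol at C7.

Step 9
Reactants: 15 (1S,2E)-1-[3,4-bis(benzyloxy)-2-(2-hydroxyethyl)-5-isopropylphenyl]-4,4-dimethylhexa-2,5-dien-1-ol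
Product: 16 (1S)-5,6-bis(benzyloxy)-1-[(E)-3,3-dimethylpenta-1,4-dienyl]-7-isopropylisochroman-3-one
Conditions: TEMPO (20 mol%), PhI(OAc)2 (2.5 equiv), CH2Cl2, rt
Reagents that add atoms: none
Why: TEMPO/PhI(OAc)2 oxidative lactonisation: the oxoammonium salt oxidises the primary alcohol selectively to the aldehyde, which the C7 hydroxyl intercepts as the six-membered lactol that is oxidised on to the lactone, leaving C7 untouched.

Step 10
Reactants: 16 (1S)-5,6-bis(benzyloxy)-1-[(E)-3,3-dimethylpenta-1,4-dienyl]-7-isopropylisochroman-3-one; 17 allyl bromide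
Product: 18 (1S)-4-allyl-5,6-bis(benzyloxy)-1-[(E)-3,3-dimethylpenta-1,4-dienyl]-7-isopropylisochroman-3-one (both C4 epimers)
Conditions: LDA (1.05 equiv), THF, −78 °C; 17, DMPU, −78 → −40 °C
Reagents that add atoms: none
Why: Alkylation of the benzylic lactone lithium enolate with allyl bromide; the new C10 centre forms as an epimer mixture, which does not matter because C10 is enolised again in step 11.

Step 11
Reactants: 18 (1S)-4-allyl-5,6-bis(benzyloxy)-1-[(E)-3,3-dimethylpenta-1,4-dienyl]-7-isopropylisochroman-3-one
Product: 21 (1R,2S)-1-allyl-7,8-bis(benzyloxy)-6-isopropyl-2-(2-methylbut-3-en-2-yl)-1,2-dihydronaphthalene-1-carboxylic acid, via silyl ketene acetal 19 (not isolated), via trimethylsilyl ester 20 (not isolated)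
Conditions: KHMDS, TMSCl, THF–toluene, −78 °C → rt; toluene, 90 °C; aq. citric acid
Reagents that add atoms: none
Why: KHMDS removes the benzylic C10–H and TMSCl traps the enolate as the 3-silyloxy-1H-isochromene 19, whose C10=C20(OSiMe3)–O–C7–C6=C5 array undergoes a concerted suprafacial [3,3] shift (Ireland–Claisen) on heating, forming C10–C5 and breaking C7–O to give silyl ester 20 and, after hydrolysis, acid 21. The closest known reaction type is the Claisen rearrangement of silyl enolates of lactones that carry an alkenyl group on the carbinol carbon, six-membered cases included, which runs through a ring-enforced boat. Ring B (C5–C6–C7–C8–C9–C10) is closed by this sigmatropic C–C bond formation inside a bicyclo[2.2.2]-like transition state with C7 and C10 as bridgeheads and O–C20, C8–C9 and C6–C5 as bridges, while the lactone ring opens in the same event. C10 is set by transfer of chirality from C7: the dienyl chain can reach C10 only on the face of the isochromene on which C7 holds it, so (7S) should give (10R). C5 is set by the alkene geometry: in the boat the (E)-alkene places H-5 over the arene bridge and the CMe2 group on the side of the O–C20 bridge, that is C4 cis to C20 (5S). The step needs the concerted path to beat heterolysis of the benzylic, allylic C7–O bond and needs enolisation at a hindered C10; a non-polar medium free of Lewis acid, the peri strain between the in-plane allyl group and the C11 benzyloxy group in 19 (relieved as C10 pyramidalises) and the conjugation gained as C6=C7 aligns with the arene should secure this.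

Step 12
Reactants: 21 (1R,2S)-1-allyl-7,8-bis(benzyloxy)-6-isopropyl-2-(2-methylbut-3-en-2-yl)-1,2-dihydronaphthalene-1-carboxylic acid
Product: 22 (5S,10R)-11,12-bis(benzyloxy)abieta-2,6,8,11,13-pentaen-20-oic acid
Conditions: Grubbs II (5 mol%), CH2Cl2, 40 °C
Reagents that add atoms: none
Why: Ring-closing metathesis of the C10 allyl group with the vinyl group on C4 closes ring A as a cyclohexene (C2=C3) with loss of ethene; the two chains are trans on ring B and can both sit pseudo-equatorial, and the unstrained internal C6=C7 bond should not take part.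

Step 13
Reactants: 22 (5S,10R)-11,12-bis(benzyloxy)abieta-2,6,8,11,13-pentaen-20-oic acid
Product: 23 (5S,10R)-11,12-bis(benzyloxy)abieta-2,6,8,11,13-pentaen-20-ol
Conditions: LiAlH4, THF, 0 °C → reflux; Fieser work-up
Reagents that add atoms: none
Why: Hydride reduction of the neopentyl carboxylic acid to the primary C20 alcohol; the alkenes and benzyl ethers are inert to LiAlH4.

Step 14
Reactants: 23 (5S,10R)-11,12-bis(benzyloxy)abieta-2,6,8,11,13-pentaen-20-ol
Product: 24 11,12-bis(benzyloxy)-7β,20-epoxyabieta-2,8,11,13-tetraene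
Conditions: TfOH (5 mol%), CH2Cl2, 0 °C
Reagents that add atoms: none
Why: Brønsted acid-catalysed Markovnikov hydroalkoxylation: protonation of the styrene at C6 gives the benzylic C7 cation (stabilised by the para C12 oxygen), which the axial C20 hydroxyl traps in a six-membered closure; the bridge can only form on the β face, so C7 is regained as (S) under control of C10.

Step 15
Reactants: 24 11,12-bis(benzyloxy)-7β,20-epoxyabieta-2,8,11,13-tetraene
Product: 26 11,12-bis(benzyloxy)-7β,20-epoxyabieta-8,11,13-trien-2α-ol, via C2 alkylborane 25 (not isolated)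
Conditions: BH3·THF, THF, 0 °C → rt; then 3 M NaOH, 30% H2O2, 0 °C
Reagents that add atoms: hydrogen peroxide, OO
Why: Hydroboration–oxidation: boron should add to C2 (not to the neopentyl C3 next to the gem-dimethyl carbon) and from the α face, because the β face of C2 is screened by the syn-axial C20 bridge carbon and the 4β-methyl group; oxidation with retention gives the equatorial 2α-alcohol (2S).

Step 16
Reactants: 26 11,12-bis(benzyloxy)-7β,20-epoxyabieta-8,11,13-trien-2α-ol
Product: 27 2α-acetoxy-11,12-bis(benzyloxy)-7β,20-epoxyabieta-8,11,13-triene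
Conditions: Ac2O, pyridine, DMAP (cat.), CH2Cl2, rt
Reagents that add atoms: acetic anhydride, CC(=O)OC(C)=O
Why: DMAP-catalysed acylation of the unhindered equatorial secondary alcohol, done while both phenols are still masked so that no selective deacylation is needed.

Step 17
Reactants: 27 2α-acetoxy-11,12-bis(benzyloxy)-7β,20-epoxyabieta-8,11,13-triene
Product: 28 2α-acetoxy-7β,20-epoxyabieta-8,11,13-triene-11,12-diol (target, CNP0485560.1)
Conditions: H2 (1 atm), 10% Pd/C, EtOAc, rt (short reaction time, under exclusion of air on work-up)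
Reagents that add atoms: none
Why: Hydrogenolysis of the two aryl benzyl ethers over Pd/C under neutral conditions; the alkyl acetate is inert and the bridged benzylic alkyl ether at C7 should be cleaved far more slowly than aryl benzyl ethers.

**Compound list**
1 | prenyl chloride (1-chloro-3-methylbut-2-ene) | CC(C)=CCCl | starting material
2 | prenylmagnesium chloride (not isolated) | CC(C)=CC[Mg]Cl | intermediate
3 | 2,2-dimethylbut-3-enal | C=CC(C)(C)C=O | intermediate
4 | diethyl [2-(methoxy(methyl)amino)-2-oxoethyl]phosphonate | CCOP(=O)(CC(=O)N(C)OC)OCC | starting material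
5 | (E)-N-methoxy-N,4,4-trimethylhexa-2,5-dienamide | CON(C)C(=O)/C=C/C(C)(C)C=C | intermediate
6 | 4-bromo-2-isopropylphenol | CC(C)c1cc(Br)ccc1O | starting material
7 | 5-bromo-2-hydroxy-3-isopropylbenzaldehyde | CC(C)c1cc(Br)cc(C=O)c1O | intermediate
8 | 5-bromo-3-isopropylbenzene-1,2-diol | CC(C)c1cc(Br)cc(O)c1O | intermediate
9 | 1,2-bis(benzyloxy)-5-bromo-3-isopropylbenzene | CC(C)c1cc(Br)cc(OCc2ccccc2)c1OCc1ccccc1 | intermediate
10 | ethylene oxide | C1CO1 | starting material
11 | [2,3-bis(benzyloxy)-6-bromo-4-isopropylphenyl]lithium (not isolated) | CC(C)c1cc(Br)c([Li])c(OCc2ccccc2)c1OCc1ccccc1 | intermediate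
12 | 2-[2,3-bis(benzyloxy)-6-bromo-4-isopropylphenyl]ethanol | CC(C)c1cc(Br)c(CCO)c(OCc2ccccc2)c1OCc1ccccc1 | intermediate
13 | lithium 2-[2,3-bis(benzyloxy)-4-isopropyl-6-lithiophenyl]ethoxide (not isolated) | CC(C)c1cc([Li])c(CCO[Li])c(OCc2ccccc2)c1OCc1ccccc1 | intermediate
14 | (E)-1-[3,4-bis(benzyloxy)-2-(2-hydroxyethyl)-5-isopropylphenyl]-4,4-dimethylhexa-2,5-dien-1-one | CC(C)c1cc(C(=O)/C=C/C(C)(C)C=C)c(CCO)c(OCc2ccccc2)c1OCc1ccccc1 | intermediate
15 | (1S,2E)-1-[3,4-bis(benzyloxy)-2-(2-hydroxyethyl)-5-isopropylphenyl]-4,4-dimethylhexa-2,5-dien-1-ol | CC(C)c1cc([C@@H](O)/C=C/C(C)(C)C=C)c(CCO)c(OCc2ccccc2)c1OCc1ccccc1 | intermediate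
16 | (1S)-5,6-bis(benzyloxy)-1-[(E)-3,3-dimethylpenta-1,4-dienyl]-7-isopropylisochroman-3-one | C1C(=O)O[C@@H](/C=C/C(C)(C)C=C)c2cc(C(C)C)c(OCc3ccccc3)c(OCc3ccccc3)c12 | intermediate
17 | allyl bromide | C=CCBr | starting material
18 | (1S)-4-allyl-5,6-bis(benzyloxy)-1-[(E)-3,3-dimethylpenta-1,4-dienyl]-7-isopropylisochroman-3-one (C4 epimers) | C=CCC1C(=O)O[C@@H](/C=C/C(C)(C)C=C)c2cc(C(C)C)c(OCc3ccccc3)c(OCc3ccccc3)c12 | intermediate
19 | (1S)-4-allyl-5,6-bis(benzyloxy)-1-[(E)-3,3-dimethylpenta-1,4-dienyl]-7-isopropyl-3-(trimethylsilyloxy)-1H-isochromene (not isolated) | C=CCC1=C(O[Si](C)(C)C)O[C@@H](/C=C/C(C)(C)C=C)c2cc(C(C)C)c(OCc3ccccc3)c(OCc3ccccc3)c12 | intermediate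
20 | trimethylsilyl (1R,2S)-1-allyl-7,8-bis(benzyloxy)-6-isopropyl-2-(2-methylbut-3-en-2-yl)-1,2-dihydronaphthalene-1-carboxylate (not isolated) | C=CC[C@@]1(C(=O)O[Si](C)(C)C)[C@H](C(C)(C)C=C)C=Cc2cc(C(C)C)c(OCc3ccccc3)c(OCc3ccccc3)c12 | intermediate
21 | (1R,2S)-1-allyl-7,8-bis(benzyloxy)-6-isopropyl-2-(2-methylbut-3-en-2-yl)-1,2-dihydronaphthalene-1-carboxylic acid | C=CC[C@@]1(C(=O)O)[C@H](C(C)(C)C=C)C=Cc2cc(C(C)C)c(OCc3ccccc3)c(OCc3ccccc3)c12 | intermediate
22 | (5S,10R)-11,12-bis(benzyloxy)abieta-2,6,8,11,13-pentaen-20-oic acid | OC(=O)[C@]12CC=CC(C)(C)[C@@H]1C=Cc1cc(C(C)C)c(OCc3ccccc3)c(OCc3ccccc3)c12 | intermediate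
23 | (5S,10R)-11,12-bis(benzyloxy)abieta-2,6,8,11,13-pentaen-20-ol | OC[C@]12CC=CC(C)(C)[C@@H]1C=Cc1cc(C(C)C)c(OCc3ccccc3)c(OCc3ccccc3)c12 | intermediate
24 | 11,12-bis(benzyloxy)-7β,20-epoxyabieta-2,8,11,13-tetraene (5S,7S,10R) | C1=CC(C)(C)[C@@H]2C[C@@H]3OC[C@@]2(C1)c1c3cc(C(C)C)c(OCc3ccccc3)c1OCc1ccccc1 | intermediate
25 | 11,12-bis(benzyloxy)-2α-boranyl-7β,20-epoxyabieta-8,11,13-triene (not isolated) | B[C@H]1CC(C)(C)[C@@H]2C[C@@H]3OC[C@@]2(C1)c1c3cc(C(C)C)c(OCc3ccccc3)c1OCc1ccccc1 | intermediate
26 | 11,12-bis(benzyloxy)-7β,20-epoxyabieta-8,11,13-trien-2α-ol | O[C@H]1CC(C)(C)[C@@H]2C[C@@H]3OC[C@@]2(C1)c1c3cc(C(C)C)c(OCc3ccccc3)c1OCc1ccccc1 | intermediate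
27 | 2α-acetoxy-11,12-bis(benzyloxy)-7β,20-epoxyabieta-8,11,13-triene | CC(=O)O[C@H]1CC(C)(C)[C@@H]2C[C@@H]3OC[C@@]2(C1)c1c3cc(C(C)C)c(OCc3ccccc3)c1OCc1ccccc1 | intermediate
28 | 2α-acetoxy-7β,20-epoxyabieta-8,11,13-triene-11,12-diol (2S,5S,7S,10R) | CC(=O)O[C@H]1CC(C)(C)[C@@H]2C[C@@H]3OC[C@@]2(C1)c1c3cc(C(C)C)c(O)c1O | target

**Totals**
Total step count: 17. Longest linear sequence: 15 steps (6 → 28, steps 3–17); steps 1–2 make the side-chain fragment 5.

**Steps most likely to fail**

Step 11 (key step). What may go wrong is slow or incomplete enolisation at the fully substituted, peri-hindered C10, or a congested boat that lets heterolysis of the benzylic, allylic C7–O bond compete and erode the transfer of chirality. The fallback sets out from lactone 16, which has no allyl group. Its less hindered ketene acetal is formed and rearranged under the same type of conditions (KHMDS, TMSCl; toluene, heat; aqueous acid) to give (2R)-7,8-bis(benzyloxy)-6-isopropyl-2-(2-methylbut-3-en-2-yl)-1,2-dihydronaphthalene-1-carboxylic acid F1, in which C5 is set by the same boat. The dianion of F1 (LDA, 2.2 equiv, THF–DMPU, −78 → 0 °C) is then alkylated with allyl bromide 17. The electrophile should enter anti to the bulky C5 substituent, so the quaternary centre is made by substrate-controlled alkylation instead of in the sigmatropic step. The route is rejoined at acid 21.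

Step 8. What may go wrong is poor facial discrimination, because both carbonyl substituents are sp2 groups of similar steric demand, giving low enantiomeric purity at C7.

Step 14. What may go wrong is that protonation of the only moderately activated styrene needs acid strong enough to start loss of benzyl ethers, protonation of C2=C3 or cationic oligomerisation before the C20 hydroxyl closes the bridge. The fallback sets out from acid 22. Trifluoroacetic acid in CH2Cl2 at 0 °C should lactonise the carboxylic acid onto C7 (the lactone is the thermodynamic sink) to give 11,12-bis(benzyloxy)abieta-2,8,11,13-tetraen-20,7β-olide F2. LiAlH4 reduces it to 11,12-bis(benzyloxy)abieta-2,8,11,13-tetraene-7β,20-diol F3. The benzylic C7 alcohol of F3 ionises under much milder acid (catalytic TsOH or PPTS, CH2Cl2, rt) and is trapped by the C20 hydroxyl on the only accessible face. The route is rejoined at ether 24.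

**Further compounds**
F1 | step 11 | (2R)-7,8-bis(benzyloxy)-6-isopropyl-2-(2-methylbut-3-en-2-yl)-1,2-dihydronaphthalene-1-carboxylic acid (C1 epimers; C2 arranged as in 21) | OC(=O)C1[C@H](C(C)(C)C=C)C=Cc2cc(C(C)C)c(OCc3ccccc3)c(OCc3ccccc3)c12
F2 | step 14 | 11,12-bis(benzyloxy)abieta-2,8,11,13-tetraen-20,7β-olide | C1=CC(C)(C)[C@@H]2C[C@@H]3OC(=O)[C@@]2(C1)c1c3cc(C(C)C)c(OCc3ccccc3)c1OCc1ccccc1
F3 | step 14 | 11,12-bis(benzyloxy)abieta-2,8,11,13-tetraene-7β,20-diol | C1=CC(C)(C)[C@@H]2C[C@H](O)c3cc(C(C)C)c(OCc4ccccc4)c(OCc4ccccc4)c3[C@]2(C1)CO
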